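**Retrosynthetic overview**

1. The target comes from its tris-silyl ether. Ring B's dienol ether and the C3–C9 bond come from adding a side-chain vinyllithium to the lactone carbonyl (C3) of a bicyclic silyl dienol ether, then acid-induced dehydration.
2. Ring A (C4a–C5–C6–C7–C8–C8a) is closed at C7–C8 by reductive aldol cyclisation of an aldehyde–enone. The enabling feature is the aldol array C6(=O)–C7(OH)(CH3)–C8(OH) of ring A: C7 is α to the C6 ketone, and its methyl can be carried as the CH2 terminus of a 2-silyloxy enone.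
3. The aldehyde–enone comes from a trans-4,5-disubstituted δ-lactone, made by Mukaiyama–Michael union of an unsaturated lactone (C1, O2, C3, C4, C4a, C8a, C8) with a biacetyl-derived bis(silyloxy)diene (C5, C6, C7, C7-methyl). C8a is set by an auxiliary-controlled hydroxymethylation.
4. The side chain (C9–C15) comes from Takai olefination of an aldehyde built by aldol addition of the (R)-lactic acid pivalaldehyde acetal to (S)-2-methylbutanal.
5. Order of ring formation: the lactone ring (future ring B: O2, C1, C8a, C4a, C4, C3) by ring-closing metathesis, then ring A by the key step, then conversion of the lactone into the cyclic dienol ether of ring B.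

Key step: step 17

Remark: atom numbers follow the isochromene skeleton of the target (O2, C1, C3, C4, C4a, C5 to C8, C8a; side chain C9 to C15); ring A is the carbocycle and ring B the pyran.

**Route**

Step 1
Reactants: 1 (S)-2-methylbutan-1-ol
Product: 2 (S)-2-methylbutanal
Conditions: TEMPO (cat.), PhI(OAc)2, CH2Cl2, 0 °C
Reagents that add atoms: none
Why: Nitroxyl-catalysed alcohol oxidation stops at the aldehyde under near-neutral conditions, so the α-stereocentre (future C13) should survive.

Step 2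
Reactants: 3 (R)-lactic acid
Product: 4 (2R,5R)-2-tert-butyl-5-methyl-1,3-dioxolan-4-one
Conditions: tBuCHO, TsOH (cat.), H2SO4 (cat.), pentane, reflux, azeotropic removal of water
Reagents that add atoms: pivalaldehyde, CC(C)(C)C=O
Why: Acid-catalysed acetalisation under equilibrating dehydration should give mainly the cis acetal (purified by crystallisation), which stores the lactate configuration in the acetal centre (self-regeneration of stereocentres).

Step 3
Reactants: 4 (2R,5R)-2-tert-butyl-5-methyl-1,3-dioxolan-4-one; 2 (S)-2-methylbutanal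
Product: 6 (2R,5S)-2-tert-butyl-5-[(1S,2S)-1-hydroxy-2-methylbutyl]-5-methyl-1,3-dioxolan-4-one, via lithium enolate 5 (not isolated)
Conditions: LiN(iPr)2, THF, −78 °C; then 2, −78 °C; aq. NH4Cl
Reagents that add atoms: none
Why: Aldol addition of the lithium enolate, in which attack anti to the tert-butyl group re-creates C11 as a quaternary carbinol and a closed chair (Zimmerman–Traxler) transition state with the enolate methyl cis to O–Li and the aldehyde residue equatorial should set C12 anti to the ring oxygen.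

Step 4
Reactants: 6 (2R,5S)-2-tert-butyl-5-[(1S,2S)-1-hydroxy-2-methylbutyl]-5-methyl-1,3-dioxolan-4-one
Product: 7 methyl (2S,3S,4S)-2,3-dihydroxy-2,4-dimethylhexanoate
Conditions: K2CO3 (cat.), MeOH, 0 °C
Reagents that add atoms: methanol, CO
Why: Base-catalysed transesterification opens the acylal and the hemiacetal left behind collapses, which frees the diol without touching the stereocentres.

Step 5
Reactants: 7 methyl (2S,3S,4S)-2,3-dihydroxy-2,4-dimethylhexanoate
Product: 8 methyl (2S,3S,4S)-2,4-dimethyl-2,3-bis(triethylsilyloxy)hexanoate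
Conditions: Et3SiOTf, 2,6-lutidine, CH2Cl2, −78 to 0 °C
Reagents that add atoms: triethylsilyl triflate, CC[Si](CC)(CC)OS(=O)(=O)C(F)(F)F
Why: Silyl triflate/lutidine silylation is strong enough to protect the tertiary as well as the secondary hydroxyl group.

Step 6
Reactants: 8 methyl (2S,3S,4S)-2,4-dimethyl-2,3-bis(triethylsilyloxy)hexanoate
Product: 9 (2S,3S,4S)-2,4-dimethyl-2,3-bis(triethylsilyloxy)hexanal
Conditions: iBu2AlH, CH2Cl2, −78 °C; aq. potassium sodium tartrate
Reagents that add atoms: none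
Why: Partial ester reduction with diisobutylaluminium hydride at low temperature should stop at the aldehyde because the hindered tetrahedral aluminate survives until work-up.

Step 7
Reactants: 9 (2S,3S,4S)-2,4-dimethyl-2,3-bis(triethylsilyloxy)hexanal
Product: 10 (1E,3R,4S,5S)-1-iodo-3,5-dimethyl-3,4-bis(triethylsilyloxy)hept-1-ene
Conditions: CrCl2, CHI3, THF, 0 to 25 °C
Reagents that add atoms: iodoform, IC(I)I
Why: Takai olefination should convert the non-enolisable aldehyde into the (E)-vinyl iodide.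

Step 8
Reactants: 11 butane-2,3-dione
Product: 12 2,3-bis(tert-butyldimethylsilyloxy)buta-1,3-diene
Conditions: tBuMe2SiOTf (2.2 equiv), Et3N, CH2Cl2, 0 °C
Reagents that add atoms: tert-butyldimethylsilyl triflate, CC(C)(C)[Si](C)(C)OS(=O)(=O)C(F)(F)F
Why: Double soft enolisation and O-silylation of the 1,2-diketone gives a CH2–CO–C(OSi)=CH2 synthon that carries C5, C6, C7 and the C7 methyl carbon.

Step 9
Reactants: 13 (S)-4-benzyl-1,3-oxazolidin-2-one; 14 but-3-enoic acid
Product: 16 (S)-4-benzyl-3-(but-3-enoyl)-1,3-oxazolidin-2-one, via mixed pivalic anhydride 15 (not isolated)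
Conditions: tBuCOCl, Et3N, THF, −20 °C; then 13, LiCl, 25 °C
Reagents that add atoms: none
Why: N-Acylation through the mixed anhydride with LiCl/Et3N activation avoids bases strong enough to conjugate the β,γ-unsaturated acyl group.

Step 10
Reactants: 16 (S)-4-benzyl-3-(but-3-enoyl)-1,3-oxazolidin-2-one
Product: 18 (S)-4-benzyl-3-[(R)-2-(hydroxymethyl)but-3-enoyl]-1,3-oxazolidin-2-one, via titanium enolate 17 (not isolated)
Conditions: TiCl4, iPr2NEt, CH2Cl2, 0 °C; then 1,3,5-trioxane, TiCl4
Reagents that add atoms: 1,3,5-trioxane, C1OCOCO1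
Why: Aldol-type hydroxymethylation of the chelated (Z)-titanium dienolate at its α-carbon, in which the formaldehyde equivalent should attack the face opposite the benzyl group of the auxiliary and so set C8a.

Step 11
Reactants: 18 (S)-4-benzyl-3-[(R)-2-(hydroxymethyl)but-3-enoyl]-1,3-oxazolidin-2-one
Product: 19 (S)-4-benzyl-3-[(R)-2-(triethylsilyloxymethyl)but-3-enoyl]-1,3-oxazolidin-2-one
Conditions: Et3SiCl, imidazole, CH2Cl2, 0 °C
Reagents that add atoms: triethylsilyl chloride, CC[Si](CC)(CC)Cl
Why: Standard silylation of the primary alcohol protects the future C8 oxygen.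

Step 12
Reactants: 19 (S)-4-benzyl-3-[(R)-2-(triethylsilyloxymethyl)but-3-enoyl]-1,3-oxazolidin-2-one
Product: 20 (S)-2-(triethylsilyloxymethyl)but-3-en-1-ol
Conditions: LiBH4, H2O (1 equiv), Et2O, 0 °C
Reagents that add atoms: none
Why: Reductive cleavage of the N-acyl oxazolidinone with LiBH4 gives the primary alcohol (future C1–O2) without epimerising the α-vinyl centre.

Step 13
Reactants: 20 (S)-2-(triethylsilyloxymethyl)but-3-en-1-ol; 21 acryloyl chloride
Product: 22 (S)-2-(triethylsilyloxymethyl)but-3-en-1-yl acrylate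
Conditions: Et3N, CH2Cl2, −20 °C
Reagents that add atoms: none
Why: O-Acylation installs C3 and C4 as an acrylate ester.

Step 14
Reactants: 22 (S)-2-(triethylsilyloxymethyl)but-3-en-1-yl acrylate
Product: 23 (S)-5-(triethylsilyloxymethyl)-5,6-dihydro-2H-pyran-2-one
Conditions: second-generation Grubbs catalyst RuCl2(=CHPh)(PCy3)(H2IMes) (5 mol%), CH2Cl2, 40 °C
Reagents that add atoms: none
Why: Ring-closing metathesis of the acrylate with the terminal vinyl group should close the six-membered unsaturated lactone (O2–C3–C4=C4a–C8a–C1).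

Step 15
Reactants: 23 (S)-5-(triethylsilyloxymethyl)-5,6-dihydro-2H-pyran-2-one; 12 2,3-bis(tert-butyldimethylsilyloxy)buta-1,3-diene
Product: 25 (4R,5S)-4-[3-(tert-butyldimethylsilyloxy)-2-oxobut-3-en-1-yl]-5-(triethylsilyloxymethyl)tetrahydro-2H-pyran-2-one, via silyl ketene acetal 24 (not isolated)
Conditions: HNTf2 (5 mol%), CH2Cl2, −78 °C; then AcOH, H2O, THF, 0 °C
Reagents that add atoms: none
Why: Mukaiyama–Michael addition catalysed by the silyl triflimide formed in situ, in which the terminal CH2 of one silyl enol ether adds to C4a anti to the C8a substituent (trans lactone) and the second silyl enol ether remains as the 2-silyloxy enone.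

Step 16
Reactants: 25 (4R,5S)-4-[3-(tert-butyldimethylsilyloxy)-2-oxobut-3-en-1-yl]-5-(triethylsilyloxymethyl)tetrahydro-2H-pyran-2-one
Product: 26 (3S,4R)-4-[3-(tert-butyldimethylsilyloxy)-2-oxobut-3-en-1-yl]-6-oxotetrahydro-2H-pyran-3-carbaldehyde
Conditions: (COCl)2, DMSO, CH2Cl2, −78 to −40 °C; then iPr2NEt
Reagents that add atoms: none
Why: Swern oxidation run directly on the primary triethylsilyl ether, which is cleaved selectively under the activated-DMSO conditions, should unmask the C8 aldehyde while the tert-butyldimethylsilyl enol ether survives.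

Step 17
Reactants: 26 (3S,4R)-4-[3-(tert-butyldimethylsilyloxy)-2-oxobut-3-en-1-yl]-6-oxotetrahydro-2H-pyran-3-carbaldehyde
Product: 27 (4aR,7S,8R,8aS)-7-(tert-butyldimethylsilyloxy)-8-hydroxy-7-methylhexahydro-1H-isochromene-3,6(4H,7H)-dione
Conditions: H2 (1 atm), Rh(COD)2OTf (10 mol%), P(2-furyl)3 (24 mol%), KOAc (30 mol%), ClCH2CH2Cl, 25 °C
Reagents that add atoms: none
Why: Proposed new method: a rhodium hydride formed from H2 should add to the unhindered CH2 terminus of the 2-silyloxy enone in its s-cis conformation (C=O and C–OSi dipoles opposed), giving a rhodium O-enolate whose new C7 methyl is cis to O–Rh and whose silyloxy group is trans and cannot chelate; this enolate should add to the aldehyde held on the same metal before H2 releases the aldolate (closest known reaction type: hydrogen-mediated and copper hydride-mediated reductive aldol cyclisations of enone–aldehydes, not yet shown for a 2-oxygenated enone that delivers a fully substituted enolate carbon). The ring closed is ring A (C4a–C5–C6–C7–C8–C8a), by 6-(enolendo)-exo-trig attack of C7 on C8. C8 is controlled by the closed chair-like (Zimmerman–Traxler) array in which rhodium bridges O6 and O8: because the trans-fused lactone holds C1 and C4 equatorial and H8a axial, the C8 oxygen must become axial, anti to H8a. C7 is controlled by the enolate geometry, which places the silyloxy group axial (trans to the C8 oxygen) and the methyl equatorial, so the 7S,8R pair follows from the 8aS centre. The step needs hydrometalation of the enone in preference to the aldehyde and lactone, aldol closure faster than protonolysis of the enolate, and no epimerisation at C8a; the terminal 1,1-disubstituted alkene, the intramolecular six-membered closure and the neutral conditions (catalytic KOAc only) should secure these.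

Step 18
Reactants: 27 (4aR,7S,8R,8aS)-7-(tert-butyldimethylsilyloxy)-8-hydroxy-7-methylhexahydro-1H-isochromene-3,6(4H,7H)-dione
Product: 29 (7S,8R,8aS)-7-(tert-butyldimethylsilyloxy)-7-methyl-8-(trimethylsilyloxy)-8,8a-dihydro-1H-isochromene-3,6(4H,7H)-dione, via bis-trimethylsilyl enol ether 28 (not isolated)
Conditions: Me3SiOTf, Et3N, CH2Cl2, −78 to 0 °C; then Pd(OAc)2, MeCN, 25 °C
Reagents that add atoms: trimethylsilyl triflate, C[Si](C)(C)OS(=O)(=O)C(F)(F)F
Why: Saegusa–Ito oxidation, in which soft enolisation can occur only towards C5 (C7 is fully substituted) and palladation/β-hydride elimination then installs the C4a=C5 double bond and erases the temporary C4a stereocentre.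

Step 19
Reactants: 29 (7S,8R,8aS)-7-(tert-butyldimethylsilyloxy)-7-methyl-8-(trimethylsilyloxy)-8,8a-dihydro-1H-isochromene-3,6(4H,7H)-dione
Product: 30 (7S,8R,8aS)-6,7-bis(tert-butyldimethylsilyloxy)-7-methyl-8-(trimethylsilyloxy)-1,7,8,8a-tetrahydro-3H-isochromen-3-one
Conditions: tBuMe2SiOTf, Et3N, CH2Cl2, −78 to 0 °C
Reagents that add atoms: tert-butyldimethylsilyl triflate, CC(C)(C)[Si](C)(C)OS(=O)(=O)C(F)(F)F
Why: Soft vinylogous enolisation, in which the silyl triflate activates the more basic enone oxygen and the amine removes the doubly activated C4 proton, gives the silyl dienol ether and leaves the lactone as the only carbonyl group.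

Step 20
Reactants: 30 (7S,8R,8aS)-6,7-bis(tert-butyldimethylsilyloxy)-7-methyl-8-(trimethylsilyloxy)-1,7,8,8a-tetrahydro-3H-isochromen-3-one; 10 (1E,3R,4S,5S)-1-iodo-3,5-dimethyl-3,4-bis(triethylsilyloxy)hept-1-ene
Product: 33 (7S,8R,8aS)-7-(tert-butyldimethylsilyloxy)-3-[(1E,3R,4S,5S)-3,5-dimethyl-3,4-bis(triethylsilyloxy)hept-1-en-1-yl]-8-hydroxy-7-methyl-8,8a-dihydro-1H-isochromen-6(7H)-one, via vinyllithium 31 (not isolated), via lactol 32 (not isolated)
Conditions: 10, tBuLi (2 equiv), Et2O, −78 °C; then 30, THF, −78 °C; then 0.1 M HCl, THF, 0 °C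
Reagents that add atoms: none
Why: Iodine–lithium exchange with retention of alkene geometry, 1,2-addition of the vinyllithium to the lactone carbonyl (C3–C9 bond) and acid-induced ionisation of the lactol with loss of water and of the C6 silyl group (a vinylogous Stork–Danheiser-type transposition) should give the dienol ether–dienone of rings B and A.

Step 21
Reactants: 33 (7S,8R,8aS)-7-(tert-butyldimethylsilyloxy)-3-[(1E,3R,4S,5S)-3,5-dimethyl-3,4-bis(triethylsilyloxy)hept-1-en-1-yl]-8-hydroxy-7-methyl-8,8a-dihydro-1H-isochromen-6(7H)-one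
Product: 34 (7S,8R,8aS)-3-[(1E,3R,4S,5S)-3,4-dihydroxy-3,5-dimethylhept-1-en-1-yl]-7,8-dihydroxy-7-methyl-8,8a-dihydro-1H-isochromen-6(7H)-one
Conditions: HF·pyridine, pyridine, THF, 0 to 25 °C
Reagents that add atoms: none
Why: Buffered fluoride desilylation should free the three silylated hydroxyl groups without retro-aldol cleavage or hydrolysis of the vinylogous ester.

**Compound list**

1 | (S)-2-methylbutan-1-ol | CC[C@H](C)CO | starting material
2 | (S)-2-methylbutanal | CC[C@H](C)C=O | intermediate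
3 | (R)-lactic acid | C[C@@H](O)C(=O)O | starting material
4 | (2R,5R)-2-tert-butyl-5-methyl-1,3-dioxolan-4-one | C[C@H]1O[C@@H](C(C)(C)C)OC1=O | intermediate
5 | lithium enolate of 4 (lithium (R)-2-tert-butyl-5-methyl-1,3-dioxol-4-olate) | [Li]OC1=C(C)O[C@@H](C(C)(C)C)O1 | intermediate
6 | (2R,5S)-2-tert-butyl-5-[(1S,2S)-1-hydroxy-2-methylbutyl]-5-methyl-1,3-dioxolan-4-one | C[C@@]1([C@@H](O)[C@@H](C)CC)O[C@@H](C(C)(C)C)OC1=O | intermediate
7 | methyl (2S,3S,4S)-2,3-dihydroxy-2,4-dimethylhexanoate | CC[C@H](C)[C@H](O)[C@](C)(O)C(=O)OC | intermediate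
8 | methyl (2S,3S,4S)-2,4-dimethyl-2,3-bis(triethylsilyloxy)hexanoate | CC[C@H](C)[C@H](O[Si](CC)(CC)CC)[C@](C)(O[Si](CC)(CC)CC)C(=O)OC | intermediate
9 | (2S,3S,4S)-2,4-dimethyl-2,3-bis(triethylsilyloxy)hexanal | CC[C@H](C)[C@H](O[Si](CC)(CC)CC)[C@](C)(O[Si](CC)(CC)CC)C=O | intermediate
10 | (1E,3R,4S,5S)-1-iodo-3,5-dimethyl-3,4-bis(triethylsilyloxy)hept-1-ene | CC[C@H](C)[C@H](O[Si](CC)(CC)CC)[C@](C)(O[Si](CC)(CC)CC)/C=C/I | intermediate
11 | butane-2,3-dione | CC(=O)C(C)=O | starting material
12 | 2,3-bis(tert-butyldimethylsilyloxy)buta-1,3-diene | C=C(O[Si](C)(C)C(C)(C)C)C(=C)O[Si](C)(C)C(C)(C)C | intermediate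
13 | (S)-4-benzyl-1,3-oxazolidin-2-one | O=C1N[C@@H](Cc2ccccc2)CO1 | starting material
14 | but-3-enoic acid | C=CCC(=O)O | starting material
15 | but-3-enoic pivalic anhydride | C=CCC(=O)OC(=O)C(C)(C)C | intermediate
16 | (S)-4-benzyl-3-(but-3-enoyl)-1,3-oxazolidin-2-one | C=CCC(=O)N1[C@@H](Cc2ccccc2)COC1=O | intermediate
17 | trichlorotitanium (Z)-dienolate of 16 | Cl[Ti](Cl)(Cl)O/C(=C\C=C)N1[C@@H](Cc2ccccc2)COC1=O | intermediate
18 | (S)-4-benzyl-3-[(R)-2-(hydroxymethyl)but-3-enoyl]-1,3-oxazolidin-2-one | O=C(N1[C@@H](Cc2ccccc2)COC1=O)[C@H](C=C)CO | intermediate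
19 | (S)-4-benzyl-3-[(R)-2-(triethylsilyloxymethyl)but-3-enoyl]-1,3-oxazolidin-2-one | O=C(N1[C@@H](Cc2ccccc2)COC1=O)[C@H](C=C)CO[Si](CC)(CC)CC | intermediate
20 | (S)-2-(triethylsilyloxymethyl)but-3-en-1-ol | OC[C@H](C=C)CO[Si](CC)(CC)CC | intermediate
21 | acryloyl chloride | C=CC(=O)Cl | starting material
22 | (S)-2-(triethylsilyloxymethyl)but-3-en-1-yl acrylate | C=CC(=O)OC[C@H](C=C)CO[Si](CC)(CC)CC | intermediate
23 | (S)-5-(triethylsilyloxymethyl)-5,6-dihydro-2H-pyran-2-one | O=C1C=C[C@H](CO[Si](CC)(CC)CC)CO1 | intermediate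
24 | tert-butyldimethylsilyl ketene acetal of lactone 25 (trans-3,4-disubstituted 6-silyloxy-3,4-dihydro-2H-pyran) | CC(C)(C)[Si](C)(C)OC1=C[C@@H](CC(=O)C(=C)O[Si](C)(C)C(C)(C)C)[C@H](CO[Si](CC)(CC)CC)CO1 | intermediate
25 | (4R,5S)-4-[3-(tert-butyldimethylsilyloxy)-2-oxobut-3-en-1-yl]-5-(triethylsilyloxymethyl)tetrahydro-2H-pyran-2-one | O=C1C[C@@H](CC(=O)C(=C)O[Si](C)(C)C(C)(C)C)[C@H](CO[Si](CC)(CC)CC)CO1 | intermediate
26 | (3S,4R)-4-[3-(tert-butyldimethylsilyloxy)-2-oxobut-3-en-1-yl]-6-oxotetrahydro-2H-pyran-3-carbaldehyde | O=C1C[C@@H](CC(=O)C(=C)O[Si](C)(C)C(C)(C)C)[C@H](C=O)CO1 | intermediate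
27 | (4aR,7S,8R,8aS)-7-(tert-butyldimethylsilyloxy)-8-hydroxy-7-methylhexahydro-1H-isochromene-3,6(4H,7H)-dione | O=C1C[C@H]2CC(=O)[C@@](C)(O[Si](C)(C)C(C)(C)C)[C@H](O)[C@@H]2CO1 | intermediate
28 | trimethylsilyl enol ether (C5=C6) and C8 trimethylsilyl ether of 27 | O=C1C[C@H]2C=C(O[Si](C)(C)C)[C@@](C)(O[Si](C)(C)C(C)(C)C)[C@H](O[Si](C)(C)C)[C@@H]2CO1 | intermediate
29 | (7S,8R,8aS)-7-(tert-butyldimethylsilyloxy)-7-methyl-8-(trimethylsilyloxy)-8,8a-dihydro-1H-isochromene-3,6(4H,7H)-dione | O=C1CC2=CC(=O)[C@@](C)(O[Si](C)(C)C(C)(C)C)[C@H](O[Si](C)(C)C)[C@@H]2CO1 | intermediate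
30 | (7S,8R,8aS)-6,7-bis(tert-butyldimethylsilyloxy)-7-methyl-8-(trimethylsilyloxy)-1,7,8,8a-tetrahydro-3H-isochromen-3-one | O=C1C=C2C=C(O[Si](C)(C)C(C)(C)C)[C@@](C)(O[Si](C)(C)C(C)(C)C)[C@H](O[Si](C)(C)C)[C@@H]2CO1 | intermediate
31 | (1E,3R,4S,5S)-3,5-dimethyl-3,4-bis(triethylsilyloxy)hept-1-en-1-yllithium | CC[C@H](C)[C@H](O[Si](CC)(CC)CC)[C@](C)(O[Si](CC)(CC)CC)/C=C/[Li] | intermediate
32 | lactol from addition of 31 to C3 of 30 (C3 configuration not defined) | CC[C@H](C)[C@H](O[Si](CC)(CC)CC)[C@](C)(O[Si](CC)(CC)CC)/C=C/C1(O)C=C2C=C(O[Si](C)(C)C(C)(C)C)[C@@](C)(O[Si](C)(C)C(C)(C)C)[C@H](O[Si](C)(C)C)[C@@H]2CO1 | intermediate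
33 | (7S,8R,8aS)-7-(tert-butyldimethylsilyloxy)-3-[(1E,3R,4S,5S)-3,5-dimethyl-3,4-bis(triethylsilyloxy)hept-1-en-1-yl]-8-hydroxy-7-methyl-8,8a-dihydro-1H-isochromen-6(7H)-one | CC[C@H](C)[C@H](O[Si](CC)(CC)CC)[C@](C)(O[Si](CC)(CC)CC)/C=C/C1=CC2=CC(=O)[C@@](C)(O[Si](C)(C)C(C)(C)C)[C@H](O)[C@@H]2CO1 | intermediate
34 | (7S,8R,8aS)-3-[(1E,3R,4S,5S)-3,4-dihydroxy-3,5-dimethylhept-1-en-1-yl]-7,8-dihydroxy-7-methyl-8,8a-dihydro-1H-isochromen-6(7H)-one | CC[C@H](C)[C@H](O)[C@](C)(O)/C=C/C1=CC2=CC(=O)[C@@](C)(O)[C@H](O)[C@@H]2CO1 | target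

**Step count and risks**

Total step count: 21.
Longest linear sequence: 13 steps (steps 9 to 21).

Steps most likely to fail:

1. Step 17 (bears the label). The enone may simply be reduced without ring closure, the enolate geometry may erode (giving the C7 or C8 epimer), or the lactone oxygen may be lost by β-elimination from the aldehyde. The fallback sets out from 25 and comes back at 27. Rhodium-catalysed conjugate hydrosilylation of 25 (Et3SiH, RhCl(PPh3)3 cat.) should give the isolable (E)-bis-silyl enediol ether F1, so the enolate geometry can be checked before ring closure. Direct Swern oxidation of its primary triethylsilyl ether should give the aldehyde F2. An intramolecular Mukaiyama aldol addition promoted by SnCl4 (CH2Cl2, −78 °C), which can bridge both oxygens, followed by aqueous work-up should return 27.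

2. Step 15. The diene may add across the lactone double bond by [4+2] cycloaddition in place of conjugate addition, or the second silyl enol ether may be lost on work-up. The fallback sets out from 23 and comes back at 25. Monosilylation of 11 (one equivalent of tBuMe2SiOTf, Et3N) should give 3-(tert-butyldimethylsilyloxy)but-3-en-2-one F3. Its kinetic lithium enolate F4 (LiN(iPr)2, THF, −78 °C) should undergo anionic Michael addition to 23 anti to the C8a substituent and give 25 after protonation.

3. Step 20. The organolithium may enolise the substrate at C8a or add twice in place of clean 1,2-addition, and the lactol may dehydrate incompletely. The fallback sets out from 30 and comes back at 33. Aminolysis of the lactone with MeNH(OMe)·HCl and Me3Al should give the hydroxy N-methoxy-N-methylamide F5. Silylation (Et3SiCl, imidazole) should give the triethylsilyl ether F6. Addition of 31 should stop at the dienyl ketone F7. Treatment with 0.1 M HCl in THF should then remove the primary silyl ether, close the hemiketal and dehydrate it to 33.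

Further compounds
F1 | step 17 | (4R,5S)-4-[(E)-3-(tert-butyldimethylsilyloxy)-2-(triethylsilyloxy)but-2-en-1-yl]-5-(triethylsilyloxymethyl)tetrahydro-2H-pyran-2-one | O=C1C[C@@H](C/C(O[Si](CC)(CC)CC)=C(/C)O[Si](C)(C)C(C)(C)C)[C@H](CO[Si](CC)(CC)CC)CO1
F2 | step 17 | (3S,4R)-4-[(E)-3-(tert-butyldimethylsilyloxy)-2-(triethylsilyloxy)but-2-en-1-yl]-6-oxotetrahydro-2H-pyran-3-carbaldehyde | O=C1C[C@@H](C/C(O[Si](CC)(CC)CC)=C(/C)O[Si](C)(C)C(C)(C)C)[C@H](C=O)CO1
F3 | step 15 | 3-(tert-butyldimethylsilyloxy)but-3-en-2-one | CC(=O)C(=C)O[Si](C)(C)C(C)(C)C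
F4 | step 15 | lithium 3-(tert-butyldimethylsilyloxy)buta-1,3-dien-2-olate | [Li]OC(=C)C(=C)O[Si](C)(C)C(C)(C)C
F5 | step 20 | (E)-2-[(3S,4R,5S)-2,3-bis(tert-butyldimethylsilyloxy)-5-(hydroxymethyl)-3-methyl-4-(trimethylsilyloxy)cyclohex-1-en-6-ylidene]-N-methoxy-N-methylacetamide (amide carbonyl cis to C8a) | CON(C)C(=O)/C=C1/C=C(O[Si](C)(C)C(C)(C)C)[C@@](C)(O[Si](C)(C)C(C)(C)C)[C@H](O[Si](C)(C)C)[C@@H]1CO
F6 | step 20 | triethylsilyl ether of F5 at the primary hydroxyl | CON(C)C(=O)/C=C1/C=C(O[Si](C)(C)C(C)(C)C)[C@@](C)(O[Si](C)(C)C(C)(C)C)[C@H](O[Si](C)(C)C)[C@@H]1CO[Si](CC)(CC)CC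
F7 | step 20 | dienyl ketone from addition of 31 to F6 (C3 ketone bearing the side chain) | CC[C@H](C)[C@H](O[Si](CC)(CC)CC)[C@](C)(O[Si](CC)(CC)CC)/C=C/C(=O)/C=C1/C=C(O[Si](C)(C)C(C)(C)C)[C@@](C)(O[Si](C)(C)C(C)(C)C)[C@H](O[Si](C)(C)C)[C@@H]1CO[Si](CC)(CC)CC
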